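## Structural features

Target 31 is a eudesmane, a decalin in which ring A (C1–C5, C10) and ring B (C5–C10) share the C5–C10 bond. It carries an isobutyrate on C3, an exocyclic methylene (C15) on C4, a hydroperoxide on C5, a methyl acrylate unit (C11=C13, ester carbon C12) on C7, an acetate on C8 and the angular methyl C14 on C10. The five stereocentres are (3S,5S,7R,8R,10R), that is 3β-acyloxy, 5α-OOH, 7β side chain (7α-H), 8β-acetoxy and 10β-methyl. C5 and C10 are adjacent, fully substituted and trans (OOH against CH3), and C7 and C8 are adjacent and cis. C3 is separated from C5 only by sp2 C4, whereas C7 and C10 are 1,4 across ring B and insulated from each other by C6 and by C8–C9. The tertiary allylic hydroperoxide (reduction, acid- or metal-induced cleavage), the acrylate (Michael acceptor) and two different esters of secondary alcohols beside a third ester are fragile, so the last steps cannot use strong base, nucleophiles, reductants or transition metals. The real difficulty is therefore not the carbon count but the oxygenated, fully substituted C5 next to C10, the differentiation of three oxygen functions, and absolute control of the remote pair C7/C10. The 5α-OOH/4(15)-ene pair is the product pattern of a singlet-oxygen ene reaction on a C4=C5 alkene, so ring A can travel as a 4-en-3-one. The key step uses the fact that the C8–C9 bond of ring B lies between C7 and C10. Each centre can be made on its own fragment with an alkene attached (vinyl on C7, propenyl on C10), and closing C8=C9 completes ring B and leaves an alkene placed for the C7 acetic acid arm to deliver O8 to the β face.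

## Logic of the disconnections

31 to 30: the C5–O bond is cut, the hydrogen returns to C15 and the alkene moves back to C4=C5. This is the retron of a singlet-oxygen ene reaction and puts the most labile group last. It removes one fully substituted stereocentre. The forward step must attack the α face and take hydrogen from C15, not from C6 or C3.

30 to 29 to 28: the O3–acyl bond is cut and O3 is traced to a silyl ether. The isobutyrate would not survive the basic steps that build the C11–C13 ester, so C3 is carried masked. Ester differentiation becomes a protecting-group exchange. Desilylation must leave the acetate and the acrylate alone.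

28 to 27 to 25: the O8–acetyl and the ester O–CH3 bonds are cut and O8 is reconnected to C12. The cis lactone stores the C7/C8 relationship and keeps the carboxyl apart from the other oxygens. Two esters are reduced to one ring. The forward opening must avoid relactonisation and conjugate addition to the methylene group.

25 to 22: the C11=C13 bond is cut. The Michael acceptor is installed late, and the skeleton simplifies to the 13-nor series. The forward step needs the lactone to be the only enolisable carbonyl, which is why C3 is not a ketone at that stage.

22 to 21 to 20: the O–Si bond and then the C3–H bond are cut. C3 becomes the carbonyl of the 4-en-3-one produced by the fragment union. The forward reduction must be 1,2-selective and must deliver hydride to the α face under control of C10.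

20 to 19 to 18: the C9–H bond is traced to C9–I, then the O8–C8 and C9–I bonds are cut together. O8 is delivered within the molecule from the C12 carboxyl on the β arm of C7, so only the cis product can form. The C8 stereocentre disappears and a C8=C9 alkene remains. The forward step needs 5-exo regiochemistry and anti addition.

18 to 17: C12 is taken down to the silyl-protected alcohol, which is the only form of the arm that tolerates an organolithium.

17 to 16: the C8=C9 bond is cut (key step). The bond lies between the two insulated stereocentres, so ring B opens to two alkenes on a monocyclic enone and no stereocentre is involved. The forward step needs only chemoselectivity among three alkenes.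

16 to 7 and 13: the C5–C6 bond is cut. C5 is the β-carbon of the enone and therefore the carbonyl carbon of a vinylogous ester, and the cut is convergent, with one stereocentre in each half. The forward step must add an alkyllithium to a hindered carbonyl and leave both stereocentres untouched.

7 to 6 to 5 to 3 to 2 to 1 (with 4): the alkene is moved back to the allyl position, then the C10–allyl bond, the carbonate O–C(O) bond, the C10–CH3 bond and the enol ether O–alkyl bond are cut. The quaternary centre arises from an enolate with no other stereochemistry, so the ligand alone decides the face. The isomerisation must stop at the propenyl stage, which the quaternary carbon ensures.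

13 to 12 to 11 to 10 to 8 and 9: the O–Si bond is cut, C12 is raised to the ester level, the C6–I bond is reconnected as the lactone O–C6 bond, and the C7–vinyl bond is cut. The lactone tells the two arms apart without protecting groups: its alkyl carbon becomes the C6 iodide and its acyl carbon becomes C12. The stereocentre comes from addition of a vinyl group to a flat butenolide. The forward steps need enantiofacial control by the catalyst and a ring opening that spares the vinyl group.

## Other disconnections considered

Alternative 1: The cut is the C10–C14 bond; the angular methyl is traced to the methylene of a cyclopropane that also holds a temporary C5–C14 bond. Forward, the zinc alkoxide of the Δ5(10)-octalin alcohol A1 (3β-hydroxy, 4α-methyl, C8 ketone as ethylene ketal) would steer the Et2Zn/CH2I2 carbenoid to the β face of the tetrasubstituted C5=C10 alkene and give the 5β,10β-methano compound A2. Later protonolysis of the C5–C14 bond would release the C10 methyl and a C5 cation that can collapse to the C4=C5 alkene needed for the ene reaction.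
- In favour: delivery is concerted and stereospecific, C10 is set relative to C3 by a cheap reagent without a chiral ligand, and the strained ring stores the unsaturation wanted later.
- Against, here: the directing oxygen is homoallylic, not allylic, and the alkene is tetrasubstituted, so rate and face selectivity are less secure. The acid opening can break C5–C14 or C10–C14 because both give tertiary cations. C7 and its arm are left for an enolate alkylation beside the C8 ketone (C7 against C9, then 7β). O8 would come from reduction of that ketone to the axial alcohol, the less favoured direction.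
- Comparison: structurally it solves ring A and C10 and leaves C7/C8, the reverse of the chosen plan. Mechanistically its key step is at least the equal of the chosen one in predictability of the face, and it is the better in avoiding a hindered carbonyl addition and a ruthenium catalyst. The ring opening and the C8 reduction are weaker than the iodolactonisation. It is linear and is not expected to be shorter, because A1 still needs its own asymmetric entry.

Alternative 2: The cut removes two ring bonds at once, C4–C5 and C9–C10, and unravels the decalin to the acyclic β-keto ester A3. A3 carries only the C7 stereocentre, an E-configured trisubstituted C5=C10 alkene and an enol acetate at C8=C9. Forward, Mn(OAc)3 (trivalent manganese) would generate the C4 radical; 6-endo addition to C5, 6-endo addition of the tertiary C10 radical to C9 and oxidation of the α-acetoxy radical would give the trans-fused diketone A4.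
- In favour: two C–C bonds, two rings, the angular methyl and the C8 oxygen in one operation from a chain. Chair-like closure places the C7 arm equatorial, which is the required 7β/10β relationship. Palladium-mediated decarboxylative dehydrogenation of the allyl ester would then unveil the 4-en-3-one.
- Against, here: C10 depends on 1,4-induction from C7 in a radical cascade and not on a catalyst. C7 sits next to the C8 carbonyl in the methyl ketone from which A3 must be made, so its configuration is at risk before the rings exist. O8 arrives as a ketone and must be reduced to the axial 8β-alcohol beside an enone. Stoichiometric oxidant and the usual side paths of polyene radical cyclisation (5-exo closure, early oxidation) also count against it.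
- Comparison: on bond economy the alternative is clearly the better (two rings and two skeletal bonds against one ring and one bond). On stereocontrol the chosen plan is safer (two independent catalysts, O8 delivered within the molecule). On step count the two are probably equal, since A4 would have to be taken on to 20 and then share the same end game.

Alternative 3: The cut is the C7–C11 bond; C11 and C12 are added as a two-carbon bromoacetal tethered to O8. Forward, Bu3SnH/AIBN would turn the bromoacetal A5 (an 8β-oxygenated 4,6-dien-3-one) into a primary radical that adds 5-exo to C7, the terminus of the dienone, and gives the cis-fused cyclic acetal A6. Oxidation of A6 would give 20 of the chosen route.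
- In favour: the tether guarantees the cis C7/C8 relationship, which is the equal of the iodolactonisation. A nucleophilic radical adding to an electron-poor dienone terminus is polarity-matched. The decalin comes from classical annulation chemistry and only one asymmetric step (for C10) is needed, which is a better point than two catalysts.
- Against, here: the stereochemical burden moves to the 8β-alcohol of A5, which has to be set relative to C10 at an axial, 1,3-diaxially hindered position by substrate control. The dienone has to be made, and hydrogen return to the dienolate radical can place the alkene at C4=C5 or C5=C6. The sequence is linear.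
- Comparison: structurally both plans reach the same lactone, the alternative with ring B already closed and the chosen plan by closing it. Mechanistically 5-exo radical closure and ring-closing metathesis are equally dependable, and both plans use tin hydride once. In step count the alternative could be equal or slightly shorter as far as 20 if A5 is quickly reached, but it offers no convergence and less freedom to vary either half.

Key step: step 11

Assumptions: eudesmane numbering is used throughout and β means the face of the C10 methyl (C14). The ligand antipodes (R)-t-BuPHOX and (R)-BINAP are specified on the basis of the established sense of induction of the (S)-ligands in the parent reactions (allylation of 2-methylcyclohexanone enolate, addition to cyclohexenone); if the sense were opposite for these substrates, the other antipode would be used.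

## Route

Step 1
Reactants: 1 2-methylcyclohexane-1,3-dione
Product: 2 3-isobutoxy-2-methylcyclohex-2-en-1-one
Conditions: i-BuOH, p-TsOH·H2O (cat.), PhMe, reflux, Dean–Stark
Reagents that add atoms: 2-methylpropan-1-ol, CC(C)CO
Why: Acid-catalysed condensation of the enolised 1,3-diketone with the alcohol under azeotropic removal of water gives the vinylogous ester; the diketone is symmetrical, so only one regioisomer can form.

Step 2
Reactants: 2 3-isobutoxy-2-methylcyclohex-2-en-1-one
Product: 3 (±)-3-isobutoxy-2,6-dimethylcyclohex-2-en-1-one
Conditions: LiN(iPr)2, THF, −78 °C; MeI, −78 → 0 °C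
Reagents that add atoms: iodomethane, CI
Why: Kinetic deprotonation of a vinylogous ester takes place at C6 (α′ to the carbonyl) and the lithium enolate is methylated there (Stork–Danheiser alkylation); the new centre is racemic and is erased in step 3.

Step 3
Reactants: 3 (±)-3-isobutoxy-2,6-dimethylcyclohex-2-en-1-one and 4 allyl chloroformate
Product: 5 allyl 5-isobutoxy-2,6-dimethylcyclohexa-1,5-dien-1-yl carbonate
Conditions: LiN(iPr)2, TMEDA, THF, −78 °C; then 4, −78 °C
Reagents that add atoms: none
Why: A second kinetic α′-deprotonation gives the fully substituted lithium enolate, which a chloroformate acylates on oxygen to the allyl enol carbonate; any C-acylated isomer (the allyl β-keto ester) would be an equally valid substrate for step 4, so the O/C ratio is not critical.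

Step 4
Reactants: 5 allyl 5-isobutoxy-2,6-dimethylcyclohexa-1,5-dien-1-yl carbonate
Product: 6 (R)-6-allyl-3-isobutoxy-2,6-dimethylcyclohex-2-en-1-one
Conditions: Pd2(dba)3 (2.5 mol %), (R)-t-BuPHOX (6 mol %), PhMe, 25 °C
Reagents that add atoms: none
Why: Decarboxylative asymmetric allylic alkylation (Tsuji allylation with a PHOX ligand): zerovalent palladium ionises the allyl carbonate, CO2 is lost and the prochiral enolate recombines with the allyl fragment inside the chiral pocket, so the ligand alone sets the quaternary centre (C10 of the target) as R.

Step 5
Reactants: 6 (R)-6-allyl-3-isobutoxy-2,6-dimethylcyclohex-2-en-1-one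
Product: 7 (R)-3-isobutoxy-2,6-dimethyl-6-[(E)-prop-1-en-1-yl]cyclohex-2-en-1-one
Conditions: RuHCl(CO)(PPh3)3 (5 mol %), PhMe, 80 °C
Reagents that add atoms: none
Why: Ruthenium hydride-catalysed alkene isomerisation (hydrometalation, β-hydride elimination) moves the terminal double bond one position inward, mainly to the E isomer, and cannot go further because the next carbon is quaternary; the stereocentre bears no hydrogen and is untouched.

Step 6
Reactants: 8 furan-2(5H)-one and 9 potassium vinyltrifluoroborate
Product: 10 (R)-4-vinyldihydrofuran-2(3H)-one
Conditions: [Rh(cod)(OH)]2 (2.5 mol %), (R)-BINAP (6 mol %), dioxane/H2O (10:1), 50 °C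
Reagents that add atoms: none
Why: Rhodium-catalysed asymmetric conjugate addition of an alkenylboron reagent (Hayashi–Miyaura reaction): the vinylrhodium–BINAP species inserts the lactone C=C from one enantioface and the rhodium enolate is hydrolysed, so the ligand sets the stereocentre (C7 of the target) as R.

Step 7
Reactants: 10 (R)-4-vinyldihydrofuran-2(3H)-one
Product: 11 ethyl (R)-3-(iodomethyl)pent-4-enoate
Conditions: Me3SiI, CH2Cl2, 0 °C → rt; then EtOH, 0 °C → rt
Reagents that add atoms: iodotrimethylsilane, C[Si](C)(C)I; ethanol, CCO
Why: Dealkylative opening of a γ-lactone: silylation of the carbonyl oxygen makes the O–CH2 carbon electrophilic, iodide opens it by SN2 at the primary carbon and ethanolysis of the silyl ester gives the iodo ester; the stereocentre is not touched, and the two arms are now different without any protecting group.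

Step 8
Reactants: 11 ethyl (R)-3-(iodomethyl)pent-4-enoate
Product: 12 (R)-3-(iodomethyl)pent-4-en-1-ol
Conditions: i-Bu2AlH (2.2 equiv), CH2Cl2, −78 → 0 °C
Reagents that add atoms: none
Why: Hydride reduction of the ester to the primary alcohol; a primary alkyl iodide is inert to this electrophilic hydride at low temperature, and the product is silylated at once because a 4-iodo alcohol can slowly close to a tetrahydrofuran.

Step 9
Reactants: 12 (R)-3-(iodomethyl)pent-4-en-1-ol
Product: 13 (R)-tert-butyl{[3-(iodomethyl)pent-4-en-1-yl]oxy}dimethylsilane
Conditions: TBSCl, imidazole, CH2Cl2, 0 °C → rt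
Reagents that add atoms: tert-butylchlorodimethylsilane, CC(C)(C)[Si](C)(C)Cl
Why: Imidazole-promoted silylation of a primary alcohol; the conditions are too weakly basic to trigger cyclisation of the iodo alcohol.

Step 10
Reactants: 13 (R)-tert-butyl{[3-(iodomethyl)pent-4-en-1-yl]oxy}dimethylsilane and 7 (R)-3-isobutoxy-2,6-dimethyl-6-[(E)-prop-1-en-1-yl]cyclohex-2-en-1-one
Product: 16 (4R)-3-[(2R)-4-(tert-butyldimethylsilyloxy)-2-vinylbutyl]-2,4-dimethyl-4-[(E)-prop-1-en-1-yl]cyclohex-2-en-1-one, via alkyllithium 14 (not isolated), via tertiary carbinol 15 (not isolated)
Conditions: t-BuLi (2.1 equiv), Et2O/pentane, −78 °C; then 7, −78 → 0 °C; then 1 M HCl, THF, 0 °C, short contact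
Reagents that add atoms: water, O
Why: Lithium–iodine exchange gives the primary alkyllithium, which adds 1,2 to the vinylogous ester carbonyl; brief aqueous acid ionises the tertiary allylic carbinol and hydrolyses the enol ether with 1,3-carbonyl transposition (Stork–Danheiser sequence), and the primary silyl ether should survive the short exposure. Both stereocentres are spectators: the homoallyllithium can only rearrange through a cyclopropylcarbinyl anion back to itself or to a less stable secondary anion, and it is used at −78 °C.

Step 11
Reactants: 16 (4R)-3-[(2R)-4-(tert-butyldimethylsilyloxy)-2-vinylbutyl]-2,4-dimethyl-4-[(E)-prop-1-en-1-yl]cyclohex-2-en-1-one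
Product: 17 12-(tert-butyldimethylsilyloxy)-13-noreudesma-4,8-dien-3-one [(4aR,7R)-7-[2-(tert-butyldimethylsilyloxy)ethyl]-1,4a-dimethyl-4,4a,7,8-tetrahydronaphthalen-2(3H)-one]
Conditions: second-generation Grubbs catalyst (H2IMes)(PCy3)Cl2Ru=CHPh (5 mol %), CH2Cl2 (0.005 M), 40 °C
Reagents that add atoms: none
Why: Ring-closing olefin metathesis by the metal carbene/metallacyclobutane mechanism: the ruthenium benzylidene first exchanges with the unhindered vinyl group on C7, the resulting C8 carbene adds across the propenyl group on C10, and cycloreversion of the ruthenacyclobutane forms C8=C9 and a ruthenium ethylidene that carries the chain and leaves as propene. The closest known reaction type is cyclohexene formation from 1,7-dienes with this catalyst, including dienes in which one alkene is 1,2-disubstituted and sits next to a quaternary carbon. Ring B closes as a six-membered carbocycle through the tether C7–C6–C5–C10; C5 is an sp2 carbon that holds both C6 and C10, and C10 is quaternary, so the two alkenes are kept close. No stereocentre is formed, because C7 and C10 were fixed in steps 6 and 4 by two independent catalysts; the minor enantiomer of either fragment ends up mainly in a diastereomer of 17 that should be removable, which should raise the enantiomeric purity of the main isomer. The step needs chemoselectivity only: the tetrasubstituted, electron-poor C4=C5 enone alkene cannot form a ruthenacycle at a useful rate, and high dilution disfavours intermolecular metathesis of the vinyl group. The E/Z composition of the propenyl group does not matter, since that carbon is expelled.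

Step 12
Reactants: 17 12-(tert-butyldimethylsilyloxy)-13-noreudesma-4,8-dien-3-one
Product: 18 3-oxo-13-noreudesma-4,8-dien-12-oic acid (7α-H, 10β-CH3)
Conditions: CrO3, H2SO4, H2O, acetone, 0 °C
Reagents that add atoms: water, O
Why: Jones oxidation applied directly to a primary tert-butyldimethylsilyl ether: the acidic medium cleaves the silyl ether and chromic acid oxidises the alcohol through the aldehyde hydrate to the acid; the enone and the isolated ring alkene are inert to the reagent at 0 °C.

Step 13
Reactants: 18 3-oxo-13-noreudesma-4,8-dien-12-oic acid
Product: 19 9α-iodo-3-oxo-13-noreudesm-4-en-8β,12-olide (7α-H, 8α-H)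
Conditions: I2, KI, NaHCO3, THF/H2O, 0 °C → rt, dark
Reagents that add atoms: iodine, II
Why: Iodolactonisation (5-exo): iodonium formation on C8=C9 is reversible, and the carboxylate on the β arm of C7 can reach only C8 and only from the β face, opening the α iodonium anti to give the cis-fused γ-lactone; this sets C8 (8β-O) from C7, with iodine 9α.

Step 14
Reactants: 19 9α-iodo-3-oxo-13-noreudesm-4-en-8β,12-olide
Product: 20 3-oxo-13-noreudesm-4-en-8β,12-olide
Conditions: Bu3SnH, AIBN (cat.), PhMe, 80 °C
Reagents that add atoms: none
Why: Radical chain dehalogenation: the stannyl radical abstracts iodine and the secondary C9 radical takes hydrogen from the tin hydride; the hindered tetrasubstituted enone and the lactone do not react with tin radicals at a competitive rate, and C9 ceases to be a stereocentre.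

Step 15
Reactants: 20 3-oxo-13-noreudesm-4-en-8β,12-olide
Product: 21 3β-hydroxy-13-noreudesm-4-en-8β,12-olide
Conditions: NaBH4, CeCl3·7H2O, MeOH, −20 → 0 °C
Reagents that add atoms: none
Why: Luche reduction: cerium-activated 1,2-reduction of the enone with hydride delivered axially from the α face, away from the axial C10 methyl that screens the β face, which gives the equatorial 3β-alcohol (C3 = S) as in 10β-methyl 4-en-3-ones generally; the lactone is not reduced under these conditions.

Step 16
Reactants: 21 3β-hydroxy-13-noreudesm-4-en-8β,12-olide
Product: 22 3β-(tert-butyldimethylsilyloxy)-13-noreudesm-4-en-8β,12-olide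
Conditions: TBSCl, imidazole, DMF, rt
Reagents that add atoms: tert-butylchlorodimethylsilane, CC(C)(C)[Si](C)(C)Cl
Why: Standard silylation of a secondary allylic alcohol; the silyl ether masks C3 against the amide base of step 17 and the hydroxide of step 18, which an isobutyrate would not survive.

Step 17
Reactants: 22 3β-(tert-butyldimethylsilyloxy)-13-noreudesm-4-en-8β,12-olide
Product: 25 3β-(tert-butyldimethylsilyloxy)eudesma-4,11(13)-dien-8β,12-olide, via Mannich base 23 (not isolated), via ammonium iodide 24 (not isolated)
Conditions: LiN(iPr)2, THF, −78 °C; CH2=NMe2+ I−, −78 → 0 °C; then MeI, THF/MeOH, rt; then aq. NaHCO3, rt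
Reagents that add atoms: N,N-dimethylmethyleneiminium iodide, C=[N+](C)C.[I-]
Why: α-Methylenation of a lactone through its lithium enolate: Mannich reaction with Eschenmoser's salt, N-methylation and base-induced β-elimination of trimethylamine give the exocyclic alkene; the lactone is the only enolisable carbonyl, and C11 ends as sp2, so its configuration in 23 and 24 is irrelevant.

Step 18
Reactants: 25 3β-(tert-butyldimethylsilyloxy)eudesma-4,11(13)-dien-8β,12-olide
Product: 27 methyl 8β-hydroxy-3β-(tert-butyldimethylsilyloxy)eudesma-4,11(13)-dien-12-oate, via lithium carboxylate 26 (not isolated)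
Conditions: LiOH·H2O, THF/H2O, rt; evaporate; MeI, DMF, rt
Reagents that add atoms: lithium hydroxide, [Li+].[OH-]; iodomethane, CI
Why: Saponification of the lactone followed by SN2 O-methylation of the carboxylate salt without acidification, so the cis hydroxy acid never has the chance to relactonise; the secondary alcohol is not alkylated under these conditions and C8 keeps its configuration because the O8–C8 bond is not broken.

Step 19
Reactants: 27 methyl 8β-hydroxy-3β-(tert-butyldimethylsilyloxy)eudesma-4,11(13)-dien-12-oate
Product: 28 methyl 8β-acetoxy-3β-(tert-butyldimethylsilyloxy)eudesma-4,11(13)-dien-12-oate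
Conditions: Ac2O, pyridine, DMAP (cat.), CH2Cl2, rt
Reagents that add atoms: acetic anhydride, CC(=O)OC(C)=O
Why: Nucleophilic catalysis by DMAP acetylates the axial 8β-alcohol faster than it can attack the neighbouring methyl ester, which locks the ring-opened form.

Step 20
Reactants: 28 methyl 8β-acetoxy-3β-(tert-butyldimethylsilyloxy)eudesma-4,11(13)-dien-12-oate
Product: 29 methyl 8β-acetoxy-3β-hydroxyeudesma-4,11(13)-dien-12-oate
Conditions: HF·pyridine, pyridine/THF, 0 °C → rt
Reagents that add atoms: none
Why: Fluoride-driven cleavage of the silyl ether under buffered, non-basic conditions, which leave the acetate, the methyl ester and the acrylate intact and do not ionise the allylic alcohol.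

Step 21
Reactants: 29 methyl 8β-acetoxy-3β-hydroxyeudesma-4,11(13)-dien-12-oate
Product: 30 methyl 8β-acetoxy-3β-(isobutyryloxy)eudesma-4,11(13)-dien-12-oate
Conditions: i-PrCOCl, pyridine, DMAP (cat.), CH2Cl2, 0 °C
Reagents that add atoms: isobutyryl chloride, CC(C)C(=O)Cl
Why: Acylation of the only free hydroxyl group; the equatorial allylic 3β-alcohol reacts readily, and no stereocentre is involved.

Step 22
Reactants: 30 methyl 8β-acetoxy-3β-(isobutyryloxy)eudesma-4,11(13)-dien-12-oate
Product: 31 methyl 8β-acetoxy-5α-hydroperoxy-3β-(isobutyryloxy)eudesma-4(15),11(13)-dien-12-oate, (3S,5S,7R,8R,10R)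
Conditions: O2, hν (visible), tetraphenylporphyrin (cat.), CH2Cl2, 0 °C
Reagents that add atoms: dioxygen, O=O
Why: Schenck ene reaction: singlet oxygen approaches the electron-rich tetrasubstituted C4=C5 alkene from the α face, anti to the axial C10 methyl, bonds to C5 and takes a hydrogen from the freely rotating C15 methyl (the α hydrogen on C6 is equatorial and badly aligned, and the one on C3 is geminal to the ester), which sets C5 as the 5α-hydroperoxide and moves the alkene to C4=C15. The electron-poor acrylate alkene does not react with this electrophilic oxidant.

## Compound list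

1 | 2-methylcyclohexane-1,3-dione | CC1C(=O)CCCC1=O | starting material
2 | 3-isobutoxy-2-methylcyclohex-2-en-1-one | CC(C)COC1=C(C)C(=O)CCC1 | intermediate
3 | (±)-3-isobutoxy-2,6-dimethylcyclohex-2-en-1-one | CC(C)COC1=C(C)C(=O)C(C)CC1 | intermediate
4 | allyl chloroformate | C=CCOC(=O)Cl | starting material
5 | allyl 5-isobutoxy-2,6-dimethylcyclohexa-1,5-dien-1-yl carbonate | C=CCOC(=O)OC1=C(C)CCC(OCC(C)C)=C1C | intermediate
6 | (R)-6-allyl-3-isobutoxy-2,6-dimethylcyclohex-2-en-1-one | C=CC[C@@]1(C)CCC(OCC(C)C)=C(C)C1=O | intermediate
7 | (R)-3-isobutoxy-2,6-dimethyl-6-[(E)-prop-1-en-1-yl]cyclohex-2-en-1-one | C/C=C/[C@@]1(C)CCC(OCC(C)C)=C(C)C1=O | intermediate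
8 | furan-2(5H)-one | O=C1C=CCO1 | starting material
9 | potassium vinyltrifluoroborate | [K+].C=C[B-](F)(F)F | starting material
10 | (R)-4-vinyldihydrofuran-2(3H)-one | O=C1C[C@H](C=C)CO1 | intermediate
11 | ethyl (R)-3-(iodomethyl)pent-4-enoate | CCOC(=O)C[C@H](C=C)CI | intermediate
12 | (R)-3-(iodomethyl)pent-4-en-1-ol | OCC[C@H](C=C)CI | intermediate
13 | (R)-tert-butyl{[3-(iodomethyl)pent-4-en-1-yl]oxy}dimethylsilane | CC(C)(C)[Si](C)(C)OCC[C@H](C=C)CI | intermediate
14 | {(2R)-2-[2-(tert-butyldimethylsilyloxy)ethyl]but-3-en-1-yl}lithium | [Li]C[C@@H](C=C)CCO[Si](C)(C)C(C)(C)C | intermediate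
15 | (6R)-1-[(2S)-4-(tert-butyldimethylsilyloxy)-2-vinylbutyl]-3-isobutoxy-2,6-dimethyl-6-[(E)-prop-1-en-1-yl]cyclohex-2-en-1-ol (both C1 epimers; same spatial arrangement at the side-chain centre as in 13) | C/C=C/[C@@]1(C)CCC(OCC(C)C)=C(C)C1(O)C[C@@H](C=C)CCO[Si](C)(C)C(C)(C)C | intermediate
16 | (4R)-3-[(2R)-4-(tert-butyldimethylsilyloxy)-2-vinylbutyl]-2,4-dimethyl-4-[(E)-prop-1-en-1-yl]cyclohex-2-en-1-one | C/C=C/[C@@]1(C)CCC(=O)C(C)=C1C[C@@H](C=C)CCO[Si](C)(C)C(C)(C)C | intermediate
17 | 12-(tert-butyldimethylsilyloxy)-13-noreudesma-4,8-dien-3-one (7α-H, 10β-CH3) | CC(C)(C)[Si](C)(C)OCC[C@H]1CC2=C(C)C(=O)CC[C@]2(C)C=C1 | intermediate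
18 | 3-oxo-13-noreudesma-4,8-dien-12-oic acid (7α-H, 10β-CH3) | OC(=O)C[C@H]1CC2=C(C)C(=O)CC[C@]2(C)C=C1 | intermediate
19 | 9α-iodo-3-oxo-13-noreudesm-4-en-8β,12-olide (7α-H, 8α-H) | O=C1C[C@H]2CC3=C(C)C(=O)CC[C@]3(C)[C@H](I)[C@H]2O1 | intermediate
20 | 3-oxo-13-noreudesm-4-en-8β,12-olide | O=C1C[C@H]2CC3=C(C)C(=O)CC[C@]3(C)C[C@H]2O1 | intermediate
21 | 3β-hydroxy-13-noreudesm-4-en-8β,12-olide | O=C1C[C@H]2CC3=C(C)[C@@H](O)CC[C@]3(C)C[C@H]2O1 | intermediate
22 | 3β-(tert-butyldimethylsilyloxy)-13-noreudesm-4-en-8β,12-olide | O=C1C[C@H]2CC3=C(C)[C@@H](O[Si](C)(C)C(C)(C)C)CC[C@]3(C)C[C@H]2O1 | intermediate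
23 | 13-(dimethylamino)-3β-(tert-butyldimethylsilyloxy)eudesm-4-en-8β,12-olide (C11 epimers) | O=C1C(CN(C)C)[C@H]2CC3=C(C)[C@@H](O[Si](C)(C)C(C)(C)C)CC[C@]3(C)C[C@H]2O1 | intermediate
24 | 13-(trimethylammonio)-3β-(tert-butyldimethylsilyloxy)eudesm-4-en-8β,12-olide iodide (C11 epimers) | O=C1C(C[N+](C)(C)C)[C@H]2CC3=C(C)[C@@H](O[Si](C)(C)C(C)(C)C)CC[C@]3(C)C[C@H]2O1.[I-] | intermediate
25 | 3β-(tert-butyldimethylsilyloxy)eudesma-4,11(13)-dien-8β,12-olide | O=C1C(=C)[C@H]2CC3=C(C)[C@@H](O[Si](C)(C)C(C)(C)C)CC[C@]3(C)C[C@H]2O1 | intermediate
26 | lithium 8β-hydroxy-3β-(tert-butyldimethylsilyloxy)eudesma-4,11(13)-dien-12-oate | [Li+].C=C(C(=O)[O-])[C@H]1CC2=C(C)[C@@H](O[Si](C)(C)C(C)(C)C)CC[C@]2(C)C[C@H]1O | intermediate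
27 | methyl 8β-hydroxy-3β-(tert-butyldimethylsilyloxy)eudesma-4,11(13)-dien-12-oate | C=C(C(=O)OC)[C@H]1CC2=C(C)[C@@H](O[Si](C)(C)C(C)(C)C)CC[C@]2(C)C[C@H]1O | intermediate
28 | methyl 8β-acetoxy-3β-(tert-butyldimethylsilyloxy)eudesma-4,11(13)-dien-12-oate | C=C(C(=O)OC)[C@H]1CC2=C(C)[C@@H](O[Si](C)(C)C(C)(C)C)CC[C@]2(C)C[C@H]1OC(C)=O | intermediate
29 | methyl 8β-acetoxy-3β-hydroxyeudesma-4,11(13)-dien-12-oate | C=C(C(=O)OC)[C@H]1CC2=C(C)[C@@H](O)CC[C@]2(C)C[C@H]1OC(C)=O | intermediate
30 | methyl 8β-acetoxy-3β-(isobutyryloxy)eudesma-4,11(13)-dien-12-oate | C=C(C(=O)OC)[C@H]1CC2=C(C)[C@@H](OC(=O)C(C)C)CC[C@]2(C)C[C@H]1OC(C)=O | intermediate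
31 | methyl 8β-acetoxy-5α-hydroperoxy-3β-(isobutyryloxy)eudesma-4(15),11(13)-dien-12-oate, (3S,5S,7R,8R,10R) | C=C(C(=O)OC)[C@H]1C[C@@]2(OO)C(=C)[C@@H](OC(=O)C(C)C)CC[C@]2(C)C[C@H]1OC(C)=O | target

## Step count and least certain steps

Total: 22 steps. Longest linear sequence: 18 steps (steps 1–5, then 10–22); the side branch to 13 has 4 steps (6–9).

Step 11 (key step). The most likely failure is slow ring closure at the propenyl terminus, which is next to the quaternary carbon. The vinyl group could then undergo intermolecular metathesis, or the C7 vinyl double bond could migrate under ruthenium hydride species formed from a long-lived catalyst. Fallback: close the ring before the enone exists. The fallback sets out from 15, isolated after a neutral NH4Cl work-up of the addition in step 10 in place of the acid treatment. With C5 still sp3 and the two alkenes on neighbouring saturated carbons, the same type of catalyst in dilute CH2Cl2 should give 3-isobutoxy-12-(tert-butyldimethylsilyloxy)-13-noreudesma-3,8-dien-5-ol F1. Brief aqueous HCl in THF then performs the hydrolysis and transposition, and the route is rejoined at 17.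

Step 6. Furan-2(5H)-one is base- and heat-sensitive and the vinylboron reagent can protodeboronate. Conversion may therefore be incomplete, or the lactone may be consumed by ring opening before the rhodium enolate is formed; the enantiofacial control on this small acceptor may also be lower than on six-membered rings. Fallback: resolution instead of asymmetric catalysis. It sets out from 8. Copper-catalysed conjugate addition of CH2=CHMgBr (CuBr·SMe2 cat., Me3SiCl, THF, −78 °C) gives racemic 4-vinyldihydrofuran-2(3H)-one F2. Aminolysis with (S)-1-phenylethylamine gives two diastereomeric hydroxy amides, from which (3R)-3-(hydroxymethyl)-N-[(1S)-1-phenylethyl]pent-4-enamide F3 is separated by crystallisation or chromatography. Hot dilute H2SO4 in dioxane closes F3 back to the lactone, and the route is rejoined at 10.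

Step 10. The carbonyl of 7 lies between a quaternary carbon and a substituted sp2 carbon. The alkyllithium may therefore act as a base (γ-deprotonation of the vinylogous ester) or be consumed by coupling and elimination during the exchange before it adds; prolonged acid could also remove the silyl group. Fallback: a Barbier coupling in which no strongly basic organometallic is preformed. It sets out from 13 and 7, which are treated together with SmI2 (divalent samarium) and HMPA in THF so that the iodide is reduced in the presence of the ketone and the carbinol 15 forms directly. The same short acid treatment then returns the route at 16. This fallback makes no compound outside the list (F0).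

Step 22. Two things can go wrong. Competing ene pathways may operate (β-face attack with removal of the axial 6β hydrogen, which puts oxygen on C4). The allylic ester also lowers the reactivity of the alkene, so the reaction may be slow enough for secondary oxidation and decomposition of the tertiary allylic hydroperoxide to intrude. Fallback: move the ene reaction forward and carry the hydroperoxide protected. It sets out from 28, whose alkene is more electron-rich.
- Photo-oxygenation of 28 under the conditions of step 22 gives methyl 8β-acetoxy-5α-hydroperoxy-3β-(tert-butyldimethylsilyloxy)eudesma-4(15),11(13)-dien-12-oate F4, which can be purified at this more robust stage.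
- 2-Methoxypropene with catalytic pyridinium p-toluenesulfonate converts F4 into the 2-methoxyprop-2-yl perketal F5.
- Tetrabutylammonium fluoride removes the silyl group to give the 3β-alcohol perketal F6.
- Isobutyryl chloride and pyridine give the 3β-isobutyrate perketal F7.
- AcOH/THF/H2O releases the hydroperoxide, and the route is rejoined at 31.

## Further compounds

F1 | step 11 | 3-isobutoxy-12-(tert-butyldimethylsilyloxy)-13-noreudesma-3,8-dien-5-ol (both C5 epimers; 7α-H, 10β-CH3) | CC(C)COC1=C(C)C2(O)C[C@H](CCO[Si](C)(C)C(C)(C)C)C=C[C@@]2(C)CC1
F2 | step 6 | (±)-4-vinyldihydrofuran-2(3H)-one | O=C1CC(C=C)CO1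
F3 | step 6 | (3R)-3-(hydroxymethyl)-N-[(1S)-1-phenylethyl]pent-4-enamide | OC[C@@H](C=C)CC(=O)N[C@@H](C)c1ccccc1
F0 | step 10 | none | none
F4 | step 22 | methyl 8β-acetoxy-5α-hydroperoxy-3β-(tert-butyldimethylsilyloxy)eudesma-4(15),11(13)-dien-12-oate | C=C(C(=O)OC)[C@H]1C[C@@]2(OO)C(=C)[C@@H](O[Si](C)(C)C(C)(C)C)CC[C@]2(C)C[C@H]1OC(C)=O
F5 | step 22 | methyl 8β-acetoxy-5α-[(2-methoxypropan-2-yl)peroxy]-3β-(tert-butyldimethylsilyloxy)eudesma-4(15),11(13)-dien-12-oate | C=C(C(=O)OC)[C@H]1C[C@@]2(OOC(C)(C)OC)C(=C)[C@@H](O[Si](C)(C)C(C)(C)C)CC[C@]2(C)C[C@H]1OC(C)=O
F6 | step 22 | methyl 8β-acetoxy-3β-hydroxy-5α-[(2-methoxypropan-2-yl)peroxy]eudesma-4(15),11(13)-dien-12-oate | C=C(C(=O)OC)[C@H]1C[C@@]2(OOC(C)(C)OC)C(=C)[C@@H](O)CC[C@]2(C)C[C@H]1OC(C)=O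
F7 | step 22 | methyl 8β-acetoxy-3β-(isobutyryloxy)-5α-[(2-methoxypropan-2-yl)peroxy]eudesma-4(15),11(13)-dien-12-oate | C=C(C(=O)OC)[C@H]1C[C@@]2(OOC(C)(C)OC)C(=C)[C@@H](OC(=O)C(C)C)CC[C@]2(C)C[C@H]1OC(C)=O
A1 | alternative 1 | 8,8-(ethylenedioxy)-4α-methyl-11,12,13,14-tetranoreudesm-5(10)-en-3β-ol | C[C@@H]1[C@@H](O)CCC2=C1CCC1(C2)OCCO1
A2 | alternative 1 | 8,8-(ethylenedioxy)-5β,14-cyclo-11,12,13-trinoreudesman-3β-ol (4α-methyl; C14 bridges C5 and C10 on the β face) | C[C@@H]1[C@@H](O)CC[C@@]23C[C@@]12CCC1(C3)OCCO1
A3 | alternative 2 | allyl (6E,9R)-10-acetoxy-9-(2-methoxy-2-oxoethyl)-2,6-dimethyl-3-oxoundeca-6,10-dienoate | C=CCOC(=O)C(C)C(=O)CC/C(C)=C/C[C@H](CC(=O)OC)C(OC(C)=O)=C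
A4 | alternative 2 | methyl 4-(allyloxycarbonyl)-3,8-dioxo-13-noreudesman-12-oate (trans-fused; 5α-H, 7α-H, 10β-CH3) | C=CCOC(=O)[C@@]1(C)C(=O)CC[C@]2(C)CC(=O)[C@@H](CC(=O)OC)C[C@@H]12
A5 | alternative 3 | 8β-(2-bromo-1-ethoxyethoxy)-11,12,13-trinoreudesma-4,6-dien-3-one (acetal carbon epimers) | O=C1CC[C@]2(C)C[C@@H](OC(CBr)OCC)C=CC2=C1C
A6 | alternative 3 | 12-ethoxy-8β,12-epoxy-13-noreudesm-4-en-3-one (C12 epimers; 7α-H, 8α-H) | O=C1CC[C@]2(C)C[C@H]3OC(OCC)C[C@H]3CC2=C1C
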